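The ten-membered carbocycle is opened at its only ring C=C bond, C1=C10. Because the C9 carbinol is allylic to this E-trisubstituted alkene, C9 can serve as a ketone that stabilises a triphenylphosphorane at C10. Its base-free intramolecular Wittig reaction with a C1 aldehyde closes the ring and sets the E-enone in one operation. The precursor is the open C1–C10 chain carrying the aldehyde, the 4,5-epoxide, 6-OAc, 7-isopropyl, 8-O-tiglate and the C9 keto ylide, with all five sp3 stereocentres already in place (anti-aldol, hydroxyl-directed epoxidation, Evans–Tishchenko reduction). Luche reduction of C9 then completes the target.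

Key step: step 17

Remark on numbering: germacrane locants are used for all open-chain compounds (C1 aldehyde carbon to C10 ylide carbon; C4–C5 epoxide, C6 OAc, C7 isopropyl, C8 tiglate, C9 carbonyl); PMB = 4-methoxybenzyl.

Remark on stereochemistry: 27 and 28 carry 4R,5R,6S,8S and the C7 configuration of the target (the C7 descriptor is R while C9 is a carbonyl and S in the target, a change of CIP priority only). The C5–O/C6–O relationship is threo, the opposite of what Felkin–Anh addition to a 2,3-epoxy aldehyde would give, so C6 is set first and the epoxide is then placed by hydroxyl direction.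

Step 1
Reactants: 1 pent-4-yn-1-ol
Product: 2 1-methoxy-4-[(pent-4-yn-1-yloxy)methyl]benzene
Conditions: NaH, PMBCl, Bu4NI (cat.), THF/DMF, 0 °C → rt
Reagents that add atoms: 4-methoxybenzyl chloride COc1ccc(CCl)cc1
Why: Williamson etherification, in which NaH removes only the hydroxyl proton (the alkyne C–H is far less acidic) and the alkoxide is benzylated at oxygen.

Step 2
Reactants: 2 1-methoxy-4-[(pent-4-yn-1-yloxy)methyl]benzene
Product: 4 (E)-6-[(4-methoxybenzyl)oxy]-3-methylhex-2-en-1-ol, via alkenylalane 3 (not isolated)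
Conditions: Me3Al, Cp2ZrCl2 (0.25 equiv), CH2Cl2, 0 °C → rt; then n-BuLi, THF, −78 °C; (CH2O)n, −78 °C → rt
Reagents that add atoms: trimethylaluminium C[Al](C)C; formaldehyde (from paraformaldehyde) C=O
Why: Negishi zirconium-catalysed carboalumination adds methyl and aluminium syn across the terminal alkyne with aluminium at the terminus, and the derived alanate is hydroxymethylated with retention, which fixes the E-trisubstituted C4=C5 alkene and its C4 methyl.

Step 3
Reactants: 4 (E)-6-[(4-methoxybenzyl)oxy]-3-methylhex-2-en-1-ol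
Product: 5 (E)-6-[(4-methoxybenzyl)oxy]-3-methylhex-2-enal
Conditions: activated MnO2, CH2Cl2, rt
Reagents that add atoms: none
Why: MnO2 oxidises allylic alcohols selectively to enals without touching the PMB ether or the alkene geometry.

Step 4
Reactants: 6 (S)-4-benzyloxazolidin-2-one; 7 3-methylbutanoyl chloride
Product: 8 (S)-4-benzyl-3-(3-methylbutanoyl)oxazolidin-2-one
Conditions: n-BuLi, THF, −78 °C; then 7, −78 → 0 °C
Reagents that add atoms: none
Why: N-acylation of the lithiated oxazolidinone by the acid chloride.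

Step 5
Reactants: 8 (S)-4-benzyl-3-(3-methylbutanoyl)oxazolidin-2-one; 5 (E)-6-[(4-methoxybenzyl)oxy]-3-methylhex-2-enal
Product: 10 (S)-4-benzyl-3-[(2R,3R,E)-3-hydroxy-2-isopropyl-8-[(4-methoxybenzyl)oxy]-5-methyloct-4-enoyl]oxazolidin-2-one, via TMS ether 9 (not isolated)
Conditions: MgCl2 (0.2 equiv), Et3N, TMSCl, EtOAc, rt; then citric acid, MeOH, 0 °C
Reagents that add atoms: chlorotrimethylsilane C[Si](C)(C)Cl (its silyl group is carried only by 9)
Why: Magnesium halide-catalysed direct anti-aldol of an N-acyloxazolidinone, in which the chelated (Z)-magnesium enolate adds to the enal (no α-proton) through a boat transition state on the face away from the benzyl group, setting C7 (R) and, through the anti relationship, C6 (R), while silylation of the aldolate drives turnover.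

Step 6
Reactants: 10 (S)-4-benzyl-3-[(2R,3R,E)-3-hydroxy-2-isopropyl-8-[(4-methoxybenzyl)oxy]-5-methyloct-4-enoyl]oxazolidin-2-one
Product: 11 (2R,3R,E)-3-hydroxy-2-isopropyl-N-methoxy-8-[(4-methoxybenzyl)oxy]-N,5-dimethyloct-4-enamide
Conditions: MeNH(OMe)·HCl, Me3Al, CH2Cl2, −20 → 0 °C
Reagents that add atoms: N,O-dimethylhydroxylamine hydrochloride CNOC.Cl
Why: Weinreb transamination, in which the aluminium amide attacks the exocyclic imide carbonyl with assistance from the aluminium alkoxide of the free β-hydroxyl; it is run before the epoxidation because Me3Al would open an epoxy alcohol.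

Step 7
Reactants: 11 (2R,3R,E)-3-hydroxy-2-isopropyl-N-methoxy-8-[(4-methoxybenzyl)oxy]-N,5-dimethyloct-4-enamide
Product: 12 (2R,3S)-3-hydroxy-2-isopropyl-N-methoxy-3-[(2R,3R)-3-{3-[(4-methoxybenzyl)oxy]propyl}-3-methyloxiran-2-yl]-N-methylpropanamide
Conditions: mCPBA, NaHCO3, CH2Cl2, 0 °C
Reagents that add atoms: 3-chloroperoxybenzoic acid OOC(=O)c1cccc(Cl)c1
Why: Hydroxyl-directed (Henbest) peracid epoxidation of the only alkene, in which allylic 1,3-strain with the cis C4 methyl holds the C6–H in the alkene plane, so oxygen delivered syn to the hydroxyl should give the threo (4R,5R) epoxy alcohol.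

Step 8
Reactants: 13 propanal; 14 propane-1,3-dithiol
Product: 15 2-ethyl-1,3-dithiane
Conditions: BF3·OEt2 (cat.), CH2Cl2, 0 °C → rt
Reagents that add atoms: none
Why: Lewis acid-catalysed dithioacetalisation of the aldehyde.

Step 9
Reactants: 12 (2R,3S)-3-hydroxy-2-isopropyl-N-methoxy-3-[(2R,3R)-3-{3-[(4-methoxybenzyl)oxy]propyl}-3-methyloxiran-2-yl]-N-methylpropanamide; 15 2-ethyl-1,3-dithiane
Product: 17 (2R,3S)-1-(2-ethyl-1,3-dithian-2-yl)-3-hydroxy-2-isopropyl-3-[(2R,3R)-3-{3-[(4-methoxybenzyl)oxy]propyl}-3-methyloxiran-2-yl]propan-1-one, via lithiated dithiane 16 (not isolated)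
Conditions: 15 (3.2 equiv), n-BuLi (3.0 equiv), THF, −30 °C; then 12, −78 → −40 °C; H2O
Reagents that add atoms: n-butyllithium [Li]CCCC (its lithium is carried only by 16)
Why: Corey–Seebach umpolung, in which the lithiated dithiane (the first equivalent removes the C6–OH proton) acylates at the Weinreb amide, whose chelated tetrahedral intermediate stops at the ketone, while the trisubstituted epoxide is not opened at this temperature.

Step 10
Reactants: 17 (2R,3S)-1-(2-ethyl-1,3-dithian-2-yl)-3-hydroxy-2-isopropyl-3-[(2R,3R)-3-{3-[(4-methoxybenzyl)oxy]propyl}-3-methyloxiran-2-yl]propan-1-one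
Product: 18 (1S,2S,3S)-3-(2-ethyl-1,3-dithian-2-yl)-3-hydroxy-2-isopropyl-1-[(2R,3R)-3-{3-[(4-methoxybenzyl)oxy]propyl}-3-methyloxiran-2-yl]propyl acetate
Conditions: SmI2 (0.3 equiv), MeCHO (10 equiv), THF, −10 °C
Reagents that add atoms: acetaldehyde CC=O
Why: Evans–Tishchenko reduction, in which the samarium-bound hemiacetal formed from the C6 hydroxyl and acetaldehyde transfers hydride to C8 through a six-membered chair, which should give the 1,3-anti (8S) alcohol and at the same time leaves the acetate on O6.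

Step 11
Reactants: 18 (1S,2S,3S)-3-(2-ethyl-1,3-dithian-2-yl)-3-hydroxy-2-isopropyl-1-[(2R,3R)-3-{3-[(4-methoxybenzyl)oxy]propyl}-3-methyloxiran-2-yl]propyl acetate
Product: 19 (1S,2S,3S)-3-hydroxy-2-isopropyl-1-[(2R,3R)-3-{3-[(4-methoxybenzyl)oxy]propyl}-3-methyloxiran-2-yl]-4-oxohexyl acetate
Conditions: MeI, CaCO3, MeCN/H2O (9:1), 40 °C
Reagents that add atoms: water O
Why: Alkylative dithiane hydrolysis (S-methylation, ring opening, hydrolysis of the thionium ion), buffered by CaCO3 so that the epoxide, the acetate and the PMB ether survive.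

Step 12
Reactants: 19 (1S,2S,3S)-3-hydroxy-2-isopropyl-1-[(2R,3R)-3-{3-[(4-methoxybenzyl)oxy]propyl}-3-methyloxiran-2-yl]-4-oxohexyl acetate; 20 (E)-2-methylbut-2-enoyl chloride
Product: 21 (4S,5R,6S)-6-acetoxy-5-isopropyl-6-[(2R,3R)-3-{3-[(4-methoxybenzyl)oxy]propyl}-3-methyloxiran-2-yl]-3-oxohexan-4-yl (E)-2-methylbut-2-enoate
Conditions: pyridine, DMAP (cat.), CH2Cl2, 0 °C
Reagents that add atoms: none
Why: DMAP-catalysed acylation of the α-ketol hydroxyl, placed after dithiane removal because the carbinol next to the quaternary dithiane carbon would be far more hindered.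

Step 13
Reactants: 21 (4S,5R,6S)-6-acetoxy-5-isopropyl-6-[(2R,3R)-3-{3-[(4-methoxybenzyl)oxy]propyl}-3-methyloxiran-2-yl]-3-oxohexan-4-yl (E)-2-methylbut-2-enoate
Product: 23 (4S,5R,6S)-6-acetoxy-2-bromo-5-isopropyl-6-[(2R,3R)-3-{3-[(4-methoxybenzyl)oxy]propyl}-3-methyloxiran-2-yl]-3-oxohexan-4-yl (E)-2-methylbut-2-enoate (both C10 epimers), via silyl enol ether 22 (not isolated)
Conditions: LiHMDS, TMSCl, THF, −78 °C; then NBS, NaHCO3, −78 → 0 °C
Reagents that add atoms: N-bromosuccinimide O=C1CCC(=O)N1Br; chlorotrimethylsilane C[Si](C)(C)Cl (its silyl group is carried only by 22)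
Why: Kinetic deprotonation of an α'-acyloxy ethyl ketone takes the unhindered C10 methylene, in situ silylation traps the enolate before any acyl transfer, and NBS brominates the silyl enol ether regiospecifically at C10 under neutral conditions.

Step 14
Reactants: 23 (4S,5R,6S)-6-acetoxy-2-bromo-5-isopropyl-6-[(2R,3R)-3-{3-[(4-methoxybenzyl)oxy]propyl}-3-methyloxiran-2-yl]-3-oxohexan-4-yl (E)-2-methylbut-2-enoate
Product: 24 (4S,5R,6S)-6-acetoxy-2-bromo-6-[(2R,3R)-3-(3-hydroxypropyl)-3-methyloxiran-2-yl]-5-isopropyl-3-oxohexan-4-yl (E)-2-methylbut-2-enoate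
Conditions: DDQ, CH2Cl2/pH 7 buffer, 0 °C → rt
Reagents that add atoms: none
Why: Oxidative PMB cleavage (hydride abstraction, hydrolysis of the oxocarbenium ion) under neutral conditions that spare the epoxide, both esters and the α-bromo ketone; the anisaldehyde is removed by chromatography so that it cannot intercept the later ylide.

Step 15
Reactants: 24 (4S,5R,6S)-6-acetoxy-2-bromo-6-[(2R,3R)-3-(3-hydroxypropyl)-3-methyloxiran-2-yl]-5-isopropyl-3-oxohexan-4-yl (E)-2-methylbut-2-enoate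
Product: 26 (4S,5R,6S)-6-acetoxy-6-[(2R,3R)-3-(3-hydroxypropyl)-3-methyloxiran-2-yl]-5-isopropyl-3-oxo-2-(triphenyl-λ5-phosphanylidene)hexan-4-yl (E)-2-methylbut-2-enoate, via phosphonium bromide 25 (not isolated)
Conditions: PPh3, MeCN, 50 °C; then aq. Na2CO3, CH2Cl2, rt
Reagents that add atoms: triphenylphosphine c1ccc(cc1)P(c1ccccc1)c1ccccc1
Why: SN2 displacement of the α-keto bromide by triphenylphosphine gives the β-keto phosphonium salt, whose acidic C10–H is removed by carbonate to give the stabilised, isolable ylide without touching esters or epoxide.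

Step 16
Reactants: 26 (4S,5R,6S)-6-acetoxy-6-[(2R,3R)-3-(3-hydroxypropyl)-3-methyloxiran-2-yl]-5-isopropyl-3-oxo-2-(triphenyl-λ5-phosphanylidene)hexan-4-yl (E)-2-methylbut-2-enoate
Product: 27 (4S,5R,6S)-6-acetoxy-5-isopropyl-6-[(2R,3R)-3-methyl-3-(3-oxopropyl)oxiran-2-yl]-3-oxo-2-(triphenyl-λ5-phosphanylidene)hexan-4-yl (E)-2-methylbut-2-enoate
Conditions: Dess–Martin periodinane, NaHCO3, CH2Cl2, 0 °C; cold work-up, crude 27 used at once
Reagents that add atoms: none
Why: Buffered Dess–Martin oxidation of the primary alcohol, which a stabilised α-methyl acyl ylide tolerates as in one-pot oxidation–Wittig sequences, and at 0 °C this ylide is too sluggish to olefinate the new aldehyde before dilution.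

Step 17
Reactants: 27 (4S,5R,6S)-6-acetoxy-5-isopropyl-6-[(2R,3R)-3-methyl-3-(3-oxopropyl)oxiran-2-yl]-3-oxo-2-(triphenyl-λ5-phosphanylidene)hexan-4-yl (E)-2-methylbut-2-enoate
Product: 28 (1(10)E,4R,5R,6S,7R,8S)-6-acetoxy-4,5-epoxy-9-oxogermacr-1(10)-en-8-yl (E)-2-methylbut-2-enoate
Conditions: toluene, 80 °C, syringe-pump addition to a final concentration near 1 mM
Reagents that add atoms: none
Why: The neutral acyl-stabilised ylide carbon C10 adds reversibly to the C1 aldehyde, and the oxaphosphetane collapses by syn-cycloreversion with loss of triphenylphosphine oxide. The closest known reaction type is the macrocyclic intramolecular Wittig olefination of ω-formyl keto phosphoranes to cyclic enones, here at the small-ring limit of that chemistry. The ten-membered carbocycle is closed by 10-exo-trig attack of C10 on the C1 carbonyl, and the elimination leaves the new C1=C10 bond inside the ring, with high dilution favouring closure over chain growth. No stereocentre is formed; the E geometry follows from the reversibility of the addition for an α-methyl acyl ylide, which places the C9 acyl group trans to C2 as a crown-like cyclodecene requires. The selectivity needed is aldehyde over the two ester carbonyls (attack on the adjacent tiglate would give a furanone), and it rests on the far higher electrophilicity of the aldehyde at 80 °C. The absence of base protects the C8 centre next to the ketone, the epoxide and both esters.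

Step 18
Reactants: 28 (1(10)E,4R,5R,6S,7R,8S)-6-acetoxy-4,5-epoxy-9-oxogermacr-1(10)-en-8-yl (E)-2-methylbut-2-enoate
Product: 29 (1(10)E,4R,5R,6S,7S,8S,9R)-6-acetoxy-4,5-epoxy-9-hydroxygermacr-1(10)-en-8-yl (E)-2-methylbut-2-enoate
Conditions: NaBH4, CeCl3·7H2O, MeOH, −78 °C
Reagents that add atoms: none
Why: Luche 1,2-reduction, in which the cerium-activated carbonyl is attacked by hard methoxyborohydride from the outer face of the ring conformer held by the C8 tiglate, which should set 9R under substrate control and leaves esters, epoxide and the alkene untouched.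

Compound list
1 | pent-4-yn-1-ol | C#CCCCO | starting material
2 | 1-methoxy-4-[(pent-4-yn-1-yloxy)methyl]benzene | C#CCCCOCc1ccc(OC)cc1 | intermediate
3 | dimethyl[(E)-5-[(4-methoxybenzyl)oxy]-2-methylpent-1-enyl]alane | C[Al](C)/C=C(\C)CCCOCc1ccc(OC)cc1 | intermediate (not isolated)
4 | (E)-6-[(4-methoxybenzyl)oxy]-3-methylhex-2-en-1-ol | OC/C=C(\C)CCCOCc1ccc(OC)cc1 | intermediate
5 | (E)-6-[(4-methoxybenzyl)oxy]-3-methylhex-2-enal | O=C/C=C(\C)CCCOCc1ccc(OC)cc1 | intermediate
6 | (S)-4-benzyloxazolidin-2-one | O=C1N[C@@H](Cc2ccccc2)CO1 | starting material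
7 | 3-methylbutanoyl chloride | CC(C)CC(Cl)=O | starting material
8 | (S)-4-benzyl-3-(3-methylbutanoyl)oxazolidin-2-one | CC(C)CC(=O)N1[C@@H](Cc2ccccc2)COC1=O | intermediate
9 | (S)-4-benzyl-3-[(2R,3R,E)-2-isopropyl-8-[(4-methoxybenzyl)oxy]-5-methyl-3-(trimethylsilyloxy)oct-4-enoyl]oxazolidin-2-one | COc1ccc(COCCC/C(C)=C/[C@@H](O[Si](C)(C)C)[C@@H](C(C)C)C(=O)N2[C@@H](Cc3ccccc3)COC2=O)cc1 | intermediate (not isolated)
10 | (S)-4-benzyl-3-[(2R,3R,E)-3-hydroxy-2-isopropyl-8-[(4-methoxybenzyl)oxy]-5-methyloct-4-enoyl]oxazolidin-2-one | COc1ccc(COCCC/C(C)=C/[C@@H](O)[C@@H](C(C)C)C(=O)N2[C@@H](Cc3ccccc3)COC2=O)cc1 | intermediate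
11 | (2R,3R,E)-3-hydroxy-2-isopropyl-N-methoxy-8-[(4-methoxybenzyl)oxy]-N,5-dimethyloct-4-enamide | COc1ccc(COCCC/C(C)=C/[C@@H](O)[C@@H](C(C)C)C(=O)N(C)OC)cc1 | intermediate
12 | (2R,3S)-3-hydroxy-2-isopropyl-N-methoxy-3-[(2R,3R)-3-{3-[(4-methoxybenzyl)oxy]propyl}-3-methyloxiran-2-yl]-N-methylpropanamide | COc1ccc(COCCC[C@@]2(C)O[C@@H]2[C@@H](O)[C@@H](C(C)C)C(=O)N(C)OC)cc1 | intermediate
13 | propanal | CCC=O | starting material
14 | propane-1,3-dithiol | SCCCS | starting material
15 | 2-ethyl-1,3-dithiane | CCC1SCCCS1 | intermediate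
16 | 2-ethyl-2-lithio-1,3-dithiane | [Li]C1(CC)SCCCS1 | intermediate (not isolated)
17 | (2R,3S)-1-(2-ethyl-1,3-dithian-2-yl)-3-hydroxy-2-isopropyl-3-[(2R,3R)-3-{3-[(4-methoxybenzyl)oxy]propyl}-3-methyloxiran-2-yl]propan-1-one | COc1ccc(COCCC[C@@]2(C)O[C@@H]2[C@@H](O)[C@@H](C(C)C)C(=O)C3(CC)SCCCS3)cc1 | intermediate
18 | (1S,2S,3S)-3-(2-ethyl-1,3-dithian-2-yl)-3-hydroxy-2-isopropyl-1-[(2R,3R)-3-{3-[(4-methoxybenzyl)oxy]propyl}-3-methyloxiran-2-yl]propyl acetate | COc1ccc(COCCC[C@@]2(C)O[C@@H]2[C@@H](OC(C)=O)[C@@H](C(C)C)[C@H](O)C3(CC)SCCCS3)cc1 | intermediate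
19 | (1S,2S,3S)-3-hydroxy-2-isopropyl-1-[(2R,3R)-3-{3-[(4-methoxybenzyl)oxy]propyl}-3-methyloxiran-2-yl]-4-oxohexyl acetate | COc1ccc(COCCC[C@@]2(C)O[C@@H]2[C@@H](OC(C)=O)[C@@H](C(C)C)[C@H](O)C(=O)CC)cc1 | intermediate
20 | (E)-2-methylbut-2-enoyl chloride (tigloyl chloride) | C/C=C(\C)C(Cl)=O | starting material
21 | (4S,5R,6S)-6-acetoxy-5-isopropyl-6-[(2R,3R)-3-{3-[(4-methoxybenzyl)oxy]propyl}-3-methyloxiran-2-yl]-3-oxohexan-4-yl (E)-2-methylbut-2-enoate | COc1ccc(COCCC[C@@]2(C)O[C@@H]2[C@@H](OC(C)=O)[C@@H](C(C)C)[C@H](OC(=O)/C(C)=C/C)C(=O)CC)cc1 | intermediate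
22 | (Z)-C9 trimethylsilyl enol ether of 21 (C9=C10) | COc1ccc(COCCC[C@@]2(C)O[C@@H]2[C@@H](OC(C)=O)[C@@H](C(C)C)[C@H](OC(=O)/C(C)=C/C)/C(O[Si](C)(C)C)=C/C)cc1 | intermediate (not isolated)
23 | (4S,5R,6S)-6-acetoxy-2-bromo-5-isopropyl-6-[(2R,3R)-3-{3-[(4-methoxybenzyl)oxy]propyl}-3-methyloxiran-2-yl]-3-oxohexan-4-yl (E)-2-methylbut-2-enoate, C10 epimers | COc1ccc(COCCC[C@@]2(C)O[C@@H]2[C@@H](OC(C)=O)[C@@H](C(C)C)[C@H](OC(=O)/C(C)=C/C)C(=O)C(C)Br)cc1 | intermediate
24 | (4S,5R,6S)-6-acetoxy-2-bromo-6-[(2R,3R)-3-(3-hydroxypropyl)-3-methyloxiran-2-yl]-5-isopropyl-3-oxohexan-4-yl (E)-2-methylbut-2-enoate, C10 epimers | OCCC[C@@]1(C)O[C@@H]1[C@@H](OC(C)=O)[C@@H](C(C)C)[C@H](OC(=O)/C(C)=C/C)C(=O)C(C)Br | intermediate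
25 | {(4S,5R,6S)-6-acetoxy-6-[(2R,3R)-3-(3-hydroxypropyl)-3-methyloxiran-2-yl]-5-isopropyl-4-[(E)-2-methylbut-2-enoyloxy]-3-oxohexan-2-yl}triphenylphosphonium bromide | OCCC[C@@]1(C)O[C@@H]1[C@@H](OC(C)=O)[C@@H](C(C)C)[C@H](OC(=O)/C(C)=C/C)C(=O)C(C)[P+](c1ccccc1)(c1ccccc1)c1ccccc1.[Br-] | intermediate (not isolated)
26 | (4S,5R,6S)-6-acetoxy-6-[(2R,3R)-3-(3-hydroxypropyl)-3-methyloxiran-2-yl]-5-isopropyl-3-oxo-2-(triphenyl-λ5-phosphanylidene)hexan-4-yl (E)-2-methylbut-2-enoate | OCCC[C@@]1(C)O[C@@H]1[C@@H](OC(C)=O)[C@@H](C(C)C)[C@H](OC(=O)/C(C)=C/C)C(=O)C(C)=P(c1ccccc1)(c1ccccc1)c1ccccc1 | intermediate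
27 | (4S,5R,6S)-6-acetoxy-5-isopropyl-6-[(2R,3R)-3-methyl-3-(3-oxopropyl)oxiran-2-yl]-3-oxo-2-(triphenyl-λ5-phosphanylidene)hexan-4-yl (E)-2-methylbut-2-enoate | O=CCC[C@@]1(C)O[C@@H]1[C@@H](OC(C)=O)[C@@H](C(C)C)[C@H](OC(=O)/C(C)=C/C)C(=O)C(C)=P(c1ccccc1)(c1ccccc1)c1ccccc1 | intermediate
28 | (1(10)E,4R,5R,6S,7R,8S)-6-acetoxy-4,5-epoxy-9-oxogermacr-1(10)-en-8-yl (E)-2-methylbut-2-enoate | C/C=C(\C)C(=O)O[C@H]1[C@H](C(C)C)[C@H](OC(C)=O)[C@H]2O[C@]2(C)CC/C=C(\C)C1=O | intermediate
29 | (1(10)E,4R,5R,6S,7S,8S,9R)-6-acetoxy-4,5-epoxy-9-hydroxygermacr-1(10)-en-8-yl (E)-2-methylbut-2-enoate (CNP0163041.1) | C/C=C(\C)C(=O)O[C@H]1[C@H](C(C)C)[C@H](OC(C)=O)[C@H]2O[C@]2(C)CC/C=C(\C)[C@H]1O | target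

Total step count: 18 (steps 4 and 8 are side branches).
Longest linear sequence: 16 steps (1–3, 5–7, 9–18).

Steps most likely to fail

Step 17. Chain growth by intermolecular olefination may outrun the strained ten-membered closure, or at the temperature needed the ylide may olefinate the neighbouring tiglate carbonyl to a five-membered furanone. The fallback forms the C1–C10 bond first as a single bond by an aldol-type closure and introduces the alkene afterwards. It sets out from 24, which is oxidised with Dess–Martin periodinane to the bromo keto aldehyde F1. Treatment of F1 with SmI2 (2.0 equiv only, so that the C–Br bond is reduced ahead of the α'-acyloxy ketone) in THF at −78 °C under high dilution generates the samarium enolate, which adds to the aldehyde in a Reformatsky-type closure to the cyclic β-hydroxy ketone F2. Mesylation of F2 (MsCl, Et3N) and elimination with DBU then give the conjugated enone, and the route is rejoined at 28.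

Step 9. Acylation of the bulky lithiated dithiane may stall because the Weinreb carbonyl is shielded by the C7 isopropyl group and the C6 alkoxide, so that 12 is recovered or enolised. The fallback sets C8 by addition to an aldehyde and no longer needs the ketone reduction of step 10. It sets out from 12, which is silylated (TESOTf, 2,6-lutidine, −78 °C) to the C6 triethylsilyl ether F3 and reduced with DIBAL-H at −78 °C to the aldehyde F4. Addition of 16 at −78 °C should follow the Felkin–Anh sense, reinforced by 1,3-anti induction from the C6 silyloxy group, and give the (8S) dithiane carbinol F5. Hydrolysis of the dithiane (MeI, CaCO3) gives the α-hydroxy ketone F6, acylation with 20 gives the tiglate F7, and buffered HF·pyridine frees the C6 alcohol F8. Acetylation of F8 (Ac2O, pyridine, DMAP) rejoins the route at 21.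

Step 18. Hydride delivery may show poor facial selectivity or prefer the inner face of the ring, so that the 9-epimer dominates. The fallback replaces substrate control by reagent control. It sets out from 28, which is reduced with (R)-2-methyl-CBS-oxazaborolidine and catecholborane in toluene at −78 °C; on the usual model, with the C10 alkenyl arm as the larger ketone substituent, this catalyst delivers hydride to the face that gives 9R. The route is rejoined at 29 and no new compound is made.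

Further compounds
F1 | step 17 | (4S,5R,6S)-6-acetoxy-2-bromo-5-isopropyl-6-[(2R,3R)-3-methyl-3-(3-oxopropyl)oxiran-2-yl]-3-oxohexan-4-yl (E)-2-methylbut-2-enoate | O=CCC[C@@]1(C)O[C@@H]1[C@@H](OC(C)=O)[C@@H](C(C)C)[C@H](OC(=O)/C(C)=C/C)C(=O)C(C)Br
F2 | step 17 | (4R,5R,6S,7R,8S)-6-acetoxy-4,5-epoxy-1-hydroxy-9-oxogermacran-8-yl (E)-2-methylbut-2-enoate, C1 and C10 epimers | C/C=C(\C)C(=O)O[C@H]1[C@H](C(C)C)[C@H](OC(C)=O)[C@H]2O[C@]2(C)CCC(O)C(C)C1=O
F3 | step 9 | C6 O-triethylsilyl ether of 12 | COc1ccc(COCCC[C@@]2(C)O[C@@H]2[C@@H](O[Si](CC)(CC)CC)[C@@H](C(C)C)C(=O)N(C)OC)cc1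
F4 | step 9 | (2R,3S)-2-isopropyl-3-[(2R,3R)-3-{3-[(4-methoxybenzyl)oxy]propyl}-3-methyloxiran-2-yl]-3-(triethylsilyloxy)propanal | COc1ccc(COCCC[C@@]2(C)O[C@@H]2[C@@H](O[Si](CC)(CC)CC)[C@@H](C(C)C)C=O)cc1
F5 | step 9 | (1S,2S,3S)-1-(2-ethyl-1,3-dithian-2-yl)-2-isopropyl-3-[(2R,3R)-3-{3-[(4-methoxybenzyl)oxy]propyl}-3-methyloxiran-2-yl]-3-(triethylsilyloxy)propan-1-ol | COc1ccc(COCCC[C@@]2(C)O[C@@H]2[C@@H](O[Si](CC)(CC)CC)[C@@H](C(C)C)[C@H](O)C3(CC)SCCCS3)cc1
F6 | step 9 | (4S,5S,6S)-4-hydroxy-5-isopropyl-6-[(2R,3R)-3-{3-[(4-methoxybenzyl)oxy]propyl}-3-methyloxiran-2-yl]-6-(triethylsilyloxy)hexan-3-one | COc1ccc(COCCC[C@@]2(C)O[C@@H]2[C@@H](O[Si](CC)(CC)CC)[C@@H](C(C)C)[C@H](O)C(=O)CC)cc1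
F7 | step 9 | (4S,5S,6S)-5-isopropyl-6-[(2R,3R)-3-{3-[(4-methoxybenzyl)oxy]propyl}-3-methyloxiran-2-yl]-3-oxo-6-(triethylsilyloxy)hexan-4-yl (E)-2-methylbut-2-enoate | COc1ccc(COCCC[C@@]2(C)O[C@@H]2[C@@H](O[Si](CC)(CC)CC)[C@@H](C(C)C)[C@H](OC(=O)/C(C)=C/C)C(=O)CC)cc1
F8 | step 9 | (4S,5R,6S)-6-hydroxy-5-isopropyl-6-[(2R,3R)-3-{3-[(4-methoxybenzyl)oxy]propyl}-3-methyloxiran-2-yl]-3-oxohexan-4-yl (E)-2-methylbut-2-enoate | COc1ccc(COCCC[C@@]2(C)O[C@@H]2[C@@H](O)[C@@H](C(C)C)[C@H](OC(=O)/C(C)=C/C)C(=O)CC)cc1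
F0 | step 18 | none | none
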